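The cyclohexene (C1 bearing the flavonol B ring, C2=C3(Me), C4H2, C5 resorcinyl, C6 aroyl) is cut at both bonds to its alkene, C1–C2 and C3–C4, so that C2=C3(Me) is a propyne unit. In one operation a nickel-catalysed formal [4+2] annulation inserts propyne between the electrophilic C4 of a coumarin (future C1) and a primary alkylzinc (future C4) carried by its C3 side chain, which already holds the C5 stereocentre. The coumarin lactone ties the B-ring phenol to the future aroyl carbon: it fixes the geometry that sets C1, later acylates the resorcinol unit, and releases the phenol that directs flavonol construction.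

Key step: step 8

Remark: cyclohexene atoms are numbered as above, and the all-trans (1R,5S,6R) arrangement is assumed to be the thermodynamic one at the epimerisable C6 (all three ring substituents equatorial).

Step 1
Reactants: 1 4-bromobenzene-1,3-diol
Product: 2 1-bromo-2,4-bis(methoxymethoxy)benzene
Conditions: MOMCl, iPr2NEt, CH2Cl2, 0 °C to rt
Reagents that add atoms: chloromethyl methyl ether (MOMCl), COCCl
Why: Williamson-type O-alkylation of both phenols gives acetal ethers that should survive organolithium, organomagnesium, organozinc and nickel chemistry and are removed together at the end.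

Step 2
Reactants: 2 1-bromo-2,4-bis(methoxymethoxy)benzene; 3 furan-2(5H)-one
Product: 6 (S)-4-[2,4-bis(methoxymethoxy)phenyl]dihydrofuran-2(3H)-one, via aryllithium 4 (not isolated), via lithium aryltrimethoxyborate 5 (not isolated)
Conditions: n-BuLi, THF, −78 °C; B(OMe)3, −78 °C to rt; then 3, [Rh(OH)(cod)]2 (3 mol %), (S)-BINAP (7 mol %), dioxane/H2O, 60 °C
Reagents that add atoms: none
Why: Hayashi–Miyaura reaction: the aryl group of borate 5 passes to rhodium, adds to the butenolide under control of (S)-BINAP on the face that should give the (S)-lactone (the future C5 centre), and water hydrolyses the rhodium enolate.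

Step 3
Reactants: 7 2,6-dihydroxybenzaldehyde
Product: 8 2-hydroxy-6-(methoxymethoxy)benzaldehyde
Conditions: MOMCl (1 equiv), iPr2NEt, CH2Cl2, 0 °C
Reagents that add atoms: chloromethyl methyl ether (MOMCl), COCCl
Why: Selective Williamson-type etherification: after the first alkylation the remaining phenol is deactivated by its hydrogen bond to the aldehyde.

Step 4
Reactants: 8 2-hydroxy-6-(methoxymethoxy)benzaldehyde
Product: 9 2-[(tert-butyldimethylsilyl)oxy]-6-(methoxymethoxy)benzaldehyde
Conditions: TBSCl, imidazole, DMF, rt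
Reagents that add atoms: tert-butyldimethylsilyl chloride (TBSCl), CC(C)(C)[Si](C)(C)Cl
Why: Silylation masks the remaining phenol during enolate chemistry and leaves it releasable by fluoride under non-acidic conditions.

Step 5
Reactants: 6 (S)-4-[2,4-bis(methoxymethoxy)phenyl]dihydrofuran-2(3H)-one; 9 2-[(tert-butyldimethylsilyl)oxy]-6-(methoxymethoxy)benzaldehyde
Product: 11 (4S)-4-[2,4-bis(methoxymethoxy)phenyl]-3-{[2-(tert-butyldimethylsilyloxy)-6-(methoxymethoxy)phenyl](hydroxy)methyl}dihydrofuran-2(3H)-one (diastereomer mixture at C3 and the carbinol carbon), via lithium enolate 10 (not isolated)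
Conditions: LiN(iPr)2, THF, −78 °C; then 9; AcOH, −78 °C
Reagents that add atoms: none
Why: Aldol addition of the lactone lithium enolate to the non-enolisable aldehyde; the two new centres are lost again in step 6 and the C4 centre of the lactone carries no acidic hydrogen, so it is untouched.

Step 6
Reactants: 11 aldol adduct from step 5
Product: 14 3-[(1R)-1-[2,4-bis(methoxymethoxy)phenyl]-2-hydroxyethyl]-5-(methoxymethoxy)-2H-chromen-2-one, via desilylated phenol 12 (not isolated), via hydroxydihydrocoumarin 13 (not isolated)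
Conditions: TBAF, THF, 0 °C to rt; then DBU, 50 °C
Reagents that add atoms: none
Why: Fluoride frees the phenoxide, which translactonises onto the butyrolactone carbonyl, and E1cB loss of water from 13 gives the aromatic coumarin (a Perkin/Knoevenagel-type coumarin synthesis), whose stability should drive the equilibria forward and which releases the primary alcohol without touching the stereocentre.

Step 7
Reactants: 14 coumarin alcohol
Product: 15 3-[(1R)-1-[2,4-bis(methoxymethoxy)phenyl]-2-iodoethyl]-5-(methoxymethoxy)-2H-chromen-2-one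
Conditions: I2, PPh3, imidazole, CH2Cl2, 0 °C
Reagents that add atoms: iodine, [I][I]
Why: Appel reaction: iodide displaces the primary alkoxyphosphonium group under buffered conditions that spare the acetal ethers.

Step 8
Reactants: 15 coumarin iodide; 16 propyne
Product: 20 (6aR,7S,10aR)-7-[2,4-bis(methoxymethoxy)phenyl]-1-(methoxymethoxy)-9-methyl-6a,7,8,10a-tetrahydro-6H-benzo[c]chromen-6-one, via alkylzinc iodide 17 (not isolated), via zinc enolate 18 (not isolated), via cis-fused epimer 19 (not isolated)
Conditions: Zn dust, LiCl, THF, 25 °C; then Ni(cod)2 (20 mol %), 16 (5 equiv), THF, 0 °C to rt; aq NH4Cl; then DBU (0.2 equiv), CH2Cl2, rt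
Reagents that add atoms: none
Why: Proposed new method: zerovalent nickel should join propyne and the coumarin C3=C4 bond by oxidative cyclisation, the unsubstituted alkyne carbon bonding to coumarin C4 (new C10–C10a bond, cyclohexene C2–C1) while the methyl-bearing carbon stays on nickel, after which the tethered primary alkylzinc transmetalates intramolecularly and C(sp2)–C(sp3) reductive elimination forms the C8–C9 bond (cyclohexene C4–C3) and releases zinc enolate 18. The closest known reaction type is the nickel-catalysed three-component alkylative coupling of enones, alkynes and organozincs, used here with the organozinc tethered to the acceptor so that it becomes a formal [4+2] annulation. The six-membered ring closes by reductive elimination from a seven-membered nickelacycle, and because both new bonds are delivered to the same side of the alkyne only the endocyclic cis alkene can form. C10a is set in the oxidative cyclisation under control of C7: with the C7–H bond eclipsing coumarin C4–H, nickel–alkyne should add anti to the C7 aryl group and syn to the CH2Zn arm, and since the lactone holds the B-ring carbon cis to the carbonyl this places the B ring and the C7 aryl cis (both equatorial); C6a is set by protonation and DBU equilibration of kinetic epimer 19 to the trans-fused lactone. The step needs alkyl transfer to win over β-hydride elimination and over ketene loss from the aryl ester enolate, which phosphine-free Ni(cod)2 and the intramolecular transmetalation should secure, and it needs C–C bond formation at the less hindered alkyne terminus, which is the normal regiochemistry of this coupling with terminal alkynes.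

Step 9
Reactants: 20 trans-fused lactone; 2 1-bromo-2,4-bis(methoxymethoxy)benzene
Product: 22 [2,4-bis(methoxymethoxy)phenyl]{(1R,2R,6S)-6-[2,4-bis(methoxymethoxy)phenyl]-2-[2-hydroxy-6-(methoxymethoxy)phenyl]-4-methylcyclohex-3-en-1-yl}methanone, via arylmagnesium bromide 21 (not isolated)
Conditions: 2, Mg turnings, LiCl, THF, rt; then 20, THF, −20 to 0 °C; aq NH4Cl
Reagents that add atoms: none
Why: Grignard acylation (nucleophilic acyl substitution): arylmagnesium bromide 21, formed by magnesium insertion into the C–Br bond of 2, adds to the activated aryl lactone, whose tetrahedral intermediate collapses with loss of the phenoxide to a hindered ketone that should resist a second addition by the moderately reactive Grignard reagent; the ring centres are not involved and the trans arrangement at the ketone α-carbon is the thermodynamic one.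

Step 10
Reactants: 22 phenol ketone
Product: 24 3-{(1R,5S,6R)-6-[2,4-bis(methoxymethoxy)benzoyl]-5-[2,4-bis(methoxymethoxy)phenyl]-3-methylcyclohex-2-en-1-yl}-2-hydroxy-4-(methoxymethoxy)benzaldehyde, via hydroxymethylphenol 23 (not isolated)
Conditions: MgCl2, Et3N, (CH2O)n, MeCN, 70 °C; aq NH4Cl
Reagents that add atoms: paraformaldehyde (formaldehyde), C=O
Why: Casnati–Skattebøl ortho-formylation: only the single free phenol forms a magnesium phenoxide, which delivers formaldehyde to its one open ortho position, and 23 is oxidised by a second formaldehyde through hydride transfer.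

Step 11
Reactants: 24 salicylaldehyde
Product: 25 3-{(1R,5S,6R)-6-[2,4-bis(methoxymethoxy)benzoyl]-5-[2,4-bis(methoxymethoxy)phenyl]-3-methylcyclohex-2-en-1-yl}-2,4-bis(methoxymethoxy)benzaldehyde
Conditions: MOMCl, iPr2NEt, DMAP (cat.), CH2Cl2, 40 °C
Reagents that add atoms: chloromethyl methyl ether (MOMCl), COCCl
Why: O-alkylation of the salicylaldehyde phenol prevents phenoxide deactivation of the aldehyde and side reactions of a free B-ring hydroxyl in the two base-mediated steps that follow.

Step 12
Reactants: 26 1-(2,4-dihydroxyphenyl)ethanone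
Product: 27 1-[2-hydroxy-4-(methoxymethoxy)phenyl]ethanone
Conditions: MOMCl (1.1 equiv), K2CO3, acetone, rt
Reagents that add atoms: chloromethyl methyl ether (MOMCl), COCCl
Why: The 4-hydroxyl is alkylated selectively because the 2-hydroxyl is hydrogen-bonded to the ketone, and that free 2-hydroxyl is needed later for closure of the pyranone ring.

Step 13
Reactants: 25 aldehyde; 27 1-[2-hydroxy-4-(methoxymethoxy)phenyl]ethanone
Product: 28 (E)-3-[3-{(1R,5S,6R)-6-[2,4-bis(methoxymethoxy)benzoyl]-5-[2,4-bis(methoxymethoxy)phenyl]-3-methylcyclohex-2-en-1-yl}-2,4-bis(methoxymethoxy)phenyl]-1-[2-hydroxy-4-(methoxymethoxy)phenyl]prop-2-en-1-one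
Conditions: KOH, EtOH, rt; AcOH
Reagents that add atoms: none
Why: Claisen–Schmidt condensation of the methyl ketone enolate with the non-enolisable aldehyde should give the (E)-2'-hydroxychalcone; the hindered tertiary α-carbon of the cyclohexenyl ketone cannot condense and at most equilibrates to the favoured all-trans arrangement.

Step 14
Reactants: 28 chalcone
Product: 30 2-[3-{(1R,5S,6R)-6-[2,4-bis(methoxymethoxy)benzoyl]-5-[2,4-bis(methoxymethoxy)phenyl]-3-methylcyclohex-2-en-1-yl}-2,4-bis(methoxymethoxy)phenyl]-3-hydroxy-7-(methoxymethoxy)-4H-chromen-4-one, via dihydroflavonol 29 (not isolated)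
Conditions: H2O2 (30% aq), NaOH, MeOH, 0 °C to rt; AcOH
Reagents that add atoms: hydrogen peroxide, OO
Why: Algar–Flynn–Oyamada reaction: alkaline hydrogen peroxide oxidises the enone, the 2'-phenoxide closes the pyranone ring to 29 and further oxidation gives the 3-hydroxyflavone, while the isolated trisubstituted alkene is inert to nucleophilic peroxide.

Step 15
Reactants: 30 protected flavonol
Product: 31 2-{3-[(1R,5S,6R)-6-(2,4-dihydroxybenzoyl)-5-(2,4-dihydroxyphenyl)-3-methylcyclohex-2-en-1-yl]-2,4-dihydroxyphenyl}-3,7-dihydroxy-4H-chromen-4-one (CNP0190989.1)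
Conditions: HCl (2 M), MeOH, 40 °C
Reagents that add atoms: none
Why: Acid-catalysed acetal exchange with methanol should cleave all seven methoxymethyl ethers as dimethoxymethane under conditions mild enough to leave the trisubstituted alkene and the three stereocentres untouched.

Compound list
1 | 4-bromobenzene-1,3-diol | Oc1ccc(Br)c(O)c1 | starting material
2 | 1-bromo-2,4-bis(methoxymethoxy)benzene | COCOc1ccc(Br)c(OCOC)c1 | intermediate
3 | furan-2(5H)-one | O=C1C=CCO1 | starting material
4 | [2,4-bis(methoxymethoxy)phenyl]lithium | COCOc1ccc([Li])c(OCOC)c1 | intermediate (not isolated)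
5 | lithium [2,4-bis(methoxymethoxy)phenyl]trimethoxyborate | COCOc1ccc([B-](OC)(OC)OC)c(OCOC)c1.[Li+] | intermediate (not isolated)
6 | (S)-4-[2,4-bis(methoxymethoxy)phenyl]dihydrofuran-2(3H)-one | O=C1C[C@@H](c2ccc(OCOC)cc2OCOC)CO1 | intermediate
7 | 2,6-dihydroxybenzaldehyde | O=Cc1c(O)cccc1O | starting material
8 | 2-hydroxy-6-(methoxymethoxy)benzaldehyde | O=Cc1c(O)cccc1OCOC | intermediate
9 | 2-[(tert-butyldimethylsilyl)oxy]-6-(methoxymethoxy)benzaldehyde | O=Cc1c(O[Si](C)(C)C(C)(C)C)cccc1OCOC | intermediate
10 | lithium enolate of lactone 6, (S) at the aryl-bearing carbon | [Li]OC1=C[C@@H](c2ccc(OCOC)cc2OCOC)CO1 | intermediate (not isolated)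
11 | (4S)-4-[2,4-bis(methoxymethoxy)phenyl]-3-{[2-(tert-butyldimethylsilyloxy)-6-(methoxymethoxy)phenyl](hydroxy)methyl}dihydrofuran-2(3H)-one, diastereomer mixture at C3 and the carbinol carbon | O=C1OC[C@H](c2ccc(OCOC)cc2OCOC)C1C(O)c3c(O[Si](C)(C)C(C)(C)C)cccc3OCOC | intermediate
12 | (4S)-4-[2,4-bis(methoxymethoxy)phenyl]-3-{hydroxy[2-hydroxy-6-(methoxymethoxy)phenyl]methyl}dihydrofuran-2(3H)-one | O=C1OC[C@H](c2ccc(OCOC)cc2OCOC)C1C(O)c3c(O)cccc3OCOC | intermediate (not isolated)
13 | 3-[(1S)-1-[2,4-bis(methoxymethoxy)phenyl]-2-hydroxyethyl]-4-hydroxy-5-(methoxymethoxy)chroman-2-one | O=C1Oc2cccc(OCOC)c2C(O)C1[C@H](CO)c3ccc(OCOC)cc3OCOC | intermediate (not isolated)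
14 | 3-[(1R)-1-[2,4-bis(methoxymethoxy)phenyl]-2-hydroxyethyl]-5-(methoxymethoxy)-2H-chromen-2-one | O=C1Oc2cccc(OCOC)c2C=C1[C@H](CO)c3ccc(OCOC)cc3OCOC | intermediate
15 | 3-[(1R)-1-[2,4-bis(methoxymethoxy)phenyl]-2-iodoethyl]-5-(methoxymethoxy)-2H-chromen-2-one | O=C1Oc2cccc(OCOC)c2C=C1[C@H](C[I])c3ccc(OCOC)cc3OCOC | intermediate
16 | propyne | CC#C | starting material
17 | alkylzinc iodide from 15, (1R) | O=C1Oc2cccc(OCOC)c2C=C1[C@H](C[Zn][I])c3ccc(OCOC)cc3OCOC | intermediate (not isolated)
18 | iodozinc enolate of lactone 20, (7R,10aS) | CC1=C[C@H]2c3c(OCOC)cccc3OC(O[Zn][I])=C2[C@@H](c4ccc(OCOC)cc4OCOC)C1 | intermediate (not isolated)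
19 | (6aS,7S,10aR) cis-fused epimer of 20 | CC1=C[C@H]2c3c(OCOC)cccc3OC(=O)[C@H]2[C@@H](c4ccc(OCOC)cc4OCOC)C1 | intermediate (not isolated)
20 | (6aR,7S,10aR)-7-[2,4-bis(methoxymethoxy)phenyl]-1-(methoxymethoxy)-9-methyl-6a,7,8,10a-tetrahydro-6H-benzo[c]chromen-6-one | CC1=C[C@H]2c3c(OCOC)cccc3OC(=O)[C@@H]2[C@@H](c4ccc(OCOC)cc4OCOC)C1 | intermediate
21 | [2,4-bis(methoxymethoxy)phenyl]magnesium bromide | COCOc1ccc([Mg]Br)c(OCOC)c1 | intermediate (not isolated)
22 | [2,4-bis(methoxymethoxy)phenyl]{(1R,2R,6S)-6-[2,4-bis(methoxymethoxy)phenyl]-2-[2-hydroxy-6-(methoxymethoxy)phenyl]-4-methylcyclohex-3-en-1-yl}methanone | CC1=C[C@@H](c2c(O)cccc2OCOC)[C@H](C(=O)c3ccc(OCOC)cc3OCOC)[C@@H](c4ccc(OCOC)cc4OCOC)C1 | intermediate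
23 | hydroxymethylphenol: as 22 with CH2OH ortho to the phenol, (1R,2R,6S) | CC1=C[C@@H](c2c(O)c(CO)ccc2OCOC)[C@H](C(=O)c3ccc(OCOC)cc3OCOC)[C@@H](c4ccc(OCOC)cc4OCOC)C1 | intermediate (not isolated)
24 | 3-{(1R,5S,6R)-6-[2,4-bis(methoxymethoxy)benzoyl]-5-[2,4-bis(methoxymethoxy)phenyl]-3-methylcyclohex-2-en-1-yl}-2-hydroxy-4-(methoxymethoxy)benzaldehyde | CC1=C[C@@H](c2c(O)c(C=O)ccc2OCOC)[C@H](C(=O)c3ccc(OCOC)cc3OCOC)[C@@H](c4ccc(OCOC)cc4OCOC)C1 | intermediate
25 | 3-{(1R,5S,6R)-6-[2,4-bis(methoxymethoxy)benzoyl]-5-[2,4-bis(methoxymethoxy)phenyl]-3-methylcyclohex-2-en-1-yl}-2,4-bis(methoxymethoxy)benzaldehyde | CC1=C[C@@H](c2c(OCOC)c(C=O)ccc2OCOC)[C@H](C(=O)c3ccc(OCOC)cc3OCOC)[C@@H](c4ccc(OCOC)cc4OCOC)C1 | intermediate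
26 | 1-(2,4-dihydroxyphenyl)ethanone | CC(=O)c1ccc(O)cc1O | starting material
27 | 1-[2-hydroxy-4-(methoxymethoxy)phenyl]ethanone | CC(=O)c1ccc(OCOC)cc1O | intermediate
28 | (E)-2'-hydroxychalcone from 25 and 27, (1R,5S,6R) in the cyclohexene | CC1=C[C@@H](c2c(OCOC)c(/C=C/C(=O)c5ccc(OCOC)cc5O)ccc2OCOC)[C@H](C(=O)c3ccc(OCOC)cc3OCOC)[C@@H](c4ccc(OCOC)cc4OCOC)C1 | intermediate
29 | dihydroflavonol (3-hydroxychroman-4-one) from 28, (1R,5S,6R) in the cyclohexene, pyranone centres undefined | CC1=C[C@@H](c2c(OCOC)c(C5Oc6cc(OCOC)ccc6C(=O)C5O)ccc2OCOC)[C@H](C(=O)c3ccc(OCOC)cc3OCOC)[C@@H](c4ccc(OCOC)cc4OCOC)C1 | intermediate (not isolated)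
30 | 2-[3-{(1R,5S,6R)-6-[2,4-bis(methoxymethoxy)benzoyl]-5-[2,4-bis(methoxymethoxy)phenyl]-3-methylcyclohex-2-en-1-yl}-2,4-bis(methoxymethoxy)phenyl]-3-hydroxy-7-(methoxymethoxy)-4H-chromen-4-one | CC1=C[C@@H](c2c(OCOC)c(-c5oc6cc(OCOC)ccc6c(=O)c5O)ccc2OCOC)[C@H](C(=O)c3ccc(OCOC)cc3OCOC)[C@@H](c4ccc(OCOC)cc4OCOC)C1 | intermediate
31 | 2-{3-[(1R,5S,6R)-6-(2,4-dihydroxybenzoyl)-5-(2,4-dihydroxyphenyl)-3-methylcyclohex-2-en-1-yl]-2,4-dihydroxyphenyl}-3,7-dihydroxy-4H-chromen-4-one | CC1=C[C@@H](c2c(O)ccc(-c3oc4cc(O)ccc4c(=O)c3O)c2O)[C@H](C(=O)c2ccc(O)cc2O)[C@@H](c2ccc(O)cc2O)C1 | target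

Total step count: 15. Longest linear sequence: 12 steps (steps 1, 2, 5, 6, 7, 8, 9, 10, 11, 13, 14, 15).

Steps most likely to fail

Step 8 (proposed new method). The alkyl transfer at nickel may not compete with β-hydride elimination, with ketene extrusion from the aryl ester enolate or with propyne oligomerisation, and facial selectivity at coumarin C4 may be poor. The fallback uses known reactions and makes the two bonds in separate operations. It sets out from iodide 15 and propyne 16 and comes back at lactone 20. Bromoboration of 16 with BBr3 gives (Z)-dibromo(2-bromoprop-1-en-1-yl)borane F1, and pinacol converts it into (Z)-2-(2-bromoprop-1-en-1-yl)-4,4,5,5-tetramethyl-1,3,2-dioxaborolane F2. The alkylzinc made from 15 (Zn dust, LiCl) is joined to F2 by Negishi coupling (Pd(PPh3)4, THF) with retention of alkene geometry, giving the (Z)-alkenyl pinacolboronate F3, which holds the C8–C9 bond. A rhodium-catalysed intramolecular 1,4-addition of the alkenylboron to the coumarin ([Rh(OH)(cod)]2, dioxane/H2O, 60 °C) then closes the ring through a chair-like arrangement with the C7 aryl equatorial, and DBU equilibration gives 20.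

Step 6. The β-hydroxy lactone may cleave by retro-aldol reaction once the phenoxide is free, or the sequence may stall before dehydration. The fallback removes the aldol hydroxyl first. It sets out from aldol adduct 11 and comes back at coumarin 14. Mesylation and elimination (MsCl, Et3N, then DBU) give the (4R,E)-arylidene lactone silyl ether F4, and TBAF buffered with AcOH gives the (4R,E)-arylidene lactone phenol F5. Irradiation at 350 nm in MeCN isomerises the alkene from E to Z, and the Z isomer lactonises spontaneously onto the phenol to give 14.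

Step 14. With the crowded, twisted B ring the phenoxide may attack the α-carbon (aurone formation), or the substrate may be over-oxidised by peroxide. The fallback avoids peroxide and builds the flavonol stepwise. It sets out from chalcone 28 and comes back at flavonol 30. Oxa-Michael cyclisation (NaOAc, EtOH, reflux) gives the flavanone F6. Hydroxylation of its kinetic enolate (LiN(SiMe3)2, 2-(phenylsulfonyl)-3-phenyloxaziridine, THF, −78 °C) gives dihydroflavonol 29, here isolated. Oxidation of the carbinol with 2-iodoxybenzoic acid in DMSO and tautomerisation of the resulting dione give 30.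

Further compounds
F1 | step 8 | (Z)-dibromo(2-bromoprop-1-en-1-yl)borane | C/C(Br)=C/B(Br)Br
F2 | step 8 | (Z)-2-(2-bromoprop-1-en-1-yl)-4,4,5,5-tetramethyl-1,3,2-dioxaborolane | C/C(Br)=C/B1OC(C)(C)C(C)(C)O1
F3 | step 8 | 3-[(1R,3Z)-1-[2,4-bis(methoxymethoxy)phenyl]-3-methyl-4-(4,4,5,5-tetramethyl-1,3,2-dioxaborolan-2-yl)but-3-en-1-yl]-5-(methoxymethoxy)-2H-chromen-2-one | O=C1Oc2cccc(OCOC)c2C=C1[C@H](C/C(C)=C\B3OC(C)(C)C(C)(C)O3)c4ccc(OCOC)cc4OCOC
F4 | step 6 | (4R)-4-[2,4-bis(methoxymethoxy)phenyl]-3-[(E)-2-(tert-butyldimethylsilyloxy)-6-(methoxymethoxy)benzylidene]dihydrofuran-2(3H)-one | O=C1OC[C@H](c2ccc(OCOC)cc2OCOC)/C1=C\c3c(O[Si](C)(C)C(C)(C)C)cccc3OCOC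
F5 | step 6 | (4R)-4-[2,4-bis(methoxymethoxy)phenyl]-3-[(E)-2-hydroxy-6-(methoxymethoxy)benzylidene]dihydrofuran-2(3H)-one | O=C1OC[C@H](c2ccc(OCOC)cc2OCOC)/C1=C\c3c(O)cccc3OCOC
F6 | step 14 | 2-[3-{(1R,5S,6R)-6-[2,4-bis(methoxymethoxy)benzoyl]-5-[2,4-bis(methoxymethoxy)phenyl]-3-methylcyclohex-2-en-1-yl}-2,4-bis(methoxymethoxy)phenyl]-7-(methoxymethoxy)chroman-4-one, C2 epimer mixture | CC1=C[C@@H](c2c(OCOC)c(C5CC(=O)c6ccc(OCOC)cc6O5)ccc2OCOC)[C@H](C(=O)c3ccc(OCOC)cc3OCOC)[C@@H](c4ccc(OCOC)cc4OCOC)C1
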